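**Plan**

- Retrosynthesis, in order: first the exocyclic C–N bond between the imidazole 2-amino nitrogen and the dehydrohydantoin carbon (back to 1-methylparabanic acid); then the imidazole C4–CH2 bond to the 4-methoxybenzyl group (Negishi coupling of an imidazol-4-yl triflate); last the C5–CH2 bond to the hydroquinone ring (Knoevenagel condensation, then hydrogenation).
- Enabling feature: the imidazole of the target carries methyl on N1, nitrogen on C2 and carbon substituents on C4 and C5. This is the ring of creatinine, whose C5 methylene next to N1 is aldol-active and whose C4 carbonyl oxygen can become a triflate leaving group.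
- Forward order: no ring is built, since both heterocycles are bought. The aldehyde is made in steps 1–3, then follow C5 arylidene formation, N-protection, hydrogenation, enol triflation (aromatisation), Negishi benzylation at C4, global deprotection and amidine formation.
- Regiochemistry of the two different benzyl groups follows from doing the aldol step at C5 before the coupling at C4.
- Stereochemistry: the target has no stereocentre. The arylidene geometry and the C5 centre of the hydrogenated imidazolone are transient and vanish on aromatisation.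

Key step: step 9

Assumption: 2,3-dimethoxy-1,4-benzoquinone and 1-methylparabanic acid are taken as catalogue compounds, like creatinine and 4-methoxybenzyl chloride.

**Route**

Step 1
Reactants: 1 2,3-dimethoxy-1,4-benzoquinone
Product: 2 2,3-dimethoxybenzene-1,4-diol
Conditions: Na2S2O4, Et2O/H2O, rt, Ar
Reagents that add atoms: none
Why: Dithionite reduction of a benzoquinone to its hydroquinone is a standard two-electron reduction that should leave the two methyl ethers untouched.

Step 2
Reactants: 2 2,3-dimethoxybenzene-1,4-diol
Product: 3 1,4-bis(methoxymethoxy)-2,3-dimethoxybenzene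
Conditions: NaH, MOMCl, DMF, 0 °C to rt
Reagents that add atoms: chloromethyl methyl ether, COCCl
Why: Williamson-type O-alkylation of the bis-phenoxide with the reactive α-chloro ether should cap both hydroxyls as acetals that later direct lithiation and are removed by acid.

Step 3
Reactants: 3 1,4-bis(methoxymethoxy)-2,3-dimethoxybenzene
Product: 5 2,5-bis(methoxymethoxy)-3,4-dimethoxybenzaldehyde, via aryllithium 4 (not isolated)
Conditions: n-BuLi (1.1 equiv), TMEDA, THF, −78 to 0 °C; DMF, −78 °C to rt; H2O
Reagents that add atoms: N,N-dimethylformamide, CN(C)C=O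
Why: Directed ortho-metalation, in which the MOM acetal guides n-BuLi to the neighbouring ring position (the two free positions are equivalent by symmetry), followed by formylation of the aryllithium with DMF.

Step 4
Reactants: 5 2,5-bis(methoxymethoxy)-3,4-dimethoxybenzaldehyde; 6 creatinine
Product: 7 (E)-2-amino-5-[2,5-bis(methoxymethoxy)-3,4-dimethoxybenzylidene]-1-methyl-1,5-dihydro-4H-imidazol-4-one
Conditions: piperidine (0.3 equiv), n-BuOH, reflux
Reagents that add atoms: none
Why: Knoevenagel condensation at the C5 methylene of creatinine, its only acidic C–H, should give the conjugated arylidene (expected mainly as the E isomer, aryl away from the N-methyl group) under basic conditions that spare the MOM acetals.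

Step 5
Reactants: 7 (E)-2-amino-5-[2,5-bis(methoxymethoxy)-3,4-dimethoxybenzylidene]-1-methyl-1,5-dihydro-4H-imidazol-4-one
Product: 8 (E)-2-[bis(tert-butoxycarbonyl)amino]-5-[2,5-bis(methoxymethoxy)-3,4-dimethoxybenzylidene]-1-methyl-1,5-dihydro-4H-imidazol-4-one
Conditions: Boc2O (3 equiv), DMAP (0.2 equiv), THF, rt
Reagents that add atoms: di-tert-butyl dicarbonate, CC(C)(C)OC(=O)OC(=O)OC(C)(C)C
Why: DMAP-catalysed exhaustive acylation of an amidine-type exocyclic amine, as with 2-aminoazines and 2-aminoazoles, should stop at the imidodicarbonate, and doing it at the arylidene stage, where C5 has no hydrogen, excludes acylation at O4 or C5.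

Step 6
Reactants: 8 (E)-2-[bis(tert-butoxycarbonyl)amino]-5-[2,5-bis(methoxymethoxy)-3,4-dimethoxybenzylidene]-1-methyl-1,5-dihydro-4H-imidazol-4-one
Product: 9 racemic 2-[bis(tert-butoxycarbonyl)amino]-5-[2,5-bis(methoxymethoxy)-3,4-dimethoxybenzyl]-1-methyl-1,5-dihydro-4H-imidazol-4-one
Conditions: H2 (1 atm), 10% Pd/C, EtOAc, rt
Reagents that add atoms: none
Why: Heterogeneous hydrogenation of the exocyclic trisubstituted alkene, as known for arylidene creatinines and hydantoins, should saturate only the C=C bond; the new C5 stereocentre forms without control (racemate) and is erased in step 7.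

Step 7
Reactants: 9 racemic 2-[bis(tert-butoxycarbonyl)amino]-5-[2,5-bis(methoxymethoxy)-3,4-dimethoxybenzyl]-1-methyl-1,5-dihydro-4H-imidazol-4-one
Product: 11 2-[bis(tert-butoxycarbonyl)amino]-5-[2,5-bis(methoxymethoxy)-3,4-dimethoxybenzyl]-1-methylimidazol-4-yl trifluoromethanesulfonate, via potassium imidazol-4-olate 10 (not isolated)
Conditions: KN(SiMe3)2 (1.1 equiv), THF, −78 °C; PhNTf2 (1.2 equiv), −78 to 0 °C
Reagents that add atoms: N-phenylbis(trifluoromethanesulfonimide), O=S(=O)(N(c1ccccc1)S(=O)(=O)C(F)(F)F)C(F)(F)F
Why: Enolate O-triflation, the same reaction that converts oxazol-4(5H)-ones and thiazol-4(5H)-ones into azol-4-yl triflates: deprotonation at C5 gives a 4-oxidoimidazole, and sulfonylation at oxygen is favoured because it makes the ring aromatic.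

Step 8
Reactants: 12 4-methoxybenzyl chloride
Product: 13 4-methoxybenzylzinc chloride (LiCl-complexed, titrated THF solution)
Conditions: Zn dust (activated with BrCH2CH2Br and Me3SiCl), LiCl, THF, 25 °C
Reagents that add atoms: zinc, [Zn]
Why: LiCl-assisted direct insertion of zinc metal into a benzylic C–Cl bond is the standard preparation of benzylic zinc chlorides and keeps Wurtz coupling low because the chloride reacts only slowly with the organozinc.

Step 9
Reactants: 11 2-[bis(tert-butoxycarbonyl)amino]-5-[2,5-bis(methoxymethoxy)-3,4-dimethoxybenzyl]-1-methylimidazol-4-yl trifluoromethanesulfonate; 13 4-methoxybenzylzinc chloride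
Product: 14 2-[bis(tert-butoxycarbonyl)amino]-5-[2,5-bis(methoxymethoxy)-3,4-dimethoxybenzyl]-4-(4-methoxybenzyl)-1-methylimidazole
Conditions: Pd(OAc)2 (5 mol %), SPhos (10 mol %), THF, 25 to 50 °C, 13 (1.5 equiv) added slowly
Reagents that add atoms: none
Why: Pd(OAc)2 and SPhos are reduced in the flask to a zerovalent palladium complex that inserts into the C4–O bond of triflate 11; the benzyl group then passes from zinc to divalent palladium, and reductive elimination forms the C4–CH2 bond and returns zerovalent palladium. The closest known reaction is the Negishi coupling of aryl and heteroaryl triflates with benzylic zinc chlorides. No ring is closed and no stereocentre is formed. The step needs chemoselectivity for C–O insertion over attack of the organozinc at sulfur and over benzyl homocoupling: 11 offers a single electrophilic site, the imidodicarbonate on C2 withdraws electron density from the ring and speeds oxidative addition, and the zinc reagent, which has no β-hydrogen and is too weakly nucleophilic to touch carbamates or acetals, is kept at low concentration by slow addition. Which benzyl group ends on which carbon is not decided here, because C5 was filled by the aldol step and only C4 bears the leaving group.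

Step 10
Reactants: 14 2-[bis(tert-butoxycarbonyl)amino]-5-[2,5-bis(methoxymethoxy)-3,4-dimethoxybenzyl]-4-(4-methoxybenzyl)-1-methylimidazole
Product: 15 2-amino-5-(2,5-dihydroxy-3,4-dimethoxybenzyl)-4-(4-methoxybenzyl)-1-methylimidazole
Conditions: HCl (3 M), MeOH, 40 °C, Ar; then degassed aq. NaHCO3; used at once
Reagents that add atoms: none
Why: Acidolysis in methanol should cleave both tert-butyl carbamates (loss of 2-methylpropene and CO2) and transacetalise both MOM ethers to dimethoxymethane in one operation, while the protonated 2-aminoimidazole is shielded from electrophiles and exclusion of air protects the hydroquinone.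

Step 11
Reactants: 15 2-amino-5-(2,5-dihydroxy-3,4-dimethoxybenzyl)-4-(4-methoxybenzyl)-1-methylimidazole; 16 1-methylparabanic acid
Product: 20 naamidine E, via silyl imidate 17 (not isolated), via bis-silyl ether 18 (not isolated), via silylated adduct 19 (not isolated)
Conditions: 16 (2 equiv), BSA (6 equiv), MeCN, 80 °C; then 15, toluene, 100 °C, Ar; then MeOH, aq. citric acid, rt
Reagents that add atoms: none
Why: Condensation of a 2-aminoimidazole with O-silylated 1-methylparabanic acid, the established entry to naamidine-type dehydrohydantoins: BSA turns the imide into a silyl imidate whose C4 takes up the exocyclic amine by addition–elimination with loss of silanol, and it also masks both phenols as trimethylsilyl ethers during heating, which the methanolic work-up removes.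

**Compound list**

1 | 2,3-dimethoxy-1,4-benzoquinone | COC1=C(OC)C(=O)C=CC1=O | starting material
2 | 2,3-dimethoxybenzene-1,4-diol | COc1c(O)ccc(O)c1OC | intermediate
3 | 1,4-bis(methoxymethoxy)-2,3-dimethoxybenzene | COCOc1ccc(OCOC)c(OC)c1OC | intermediate
4 | [2,5-bis(methoxymethoxy)-3,4-dimethoxyphenyl]lithium | [Li]c1cc(OCOC)c(OC)c(OC)c1OCOC | intermediate
5 | 2,5-bis(methoxymethoxy)-3,4-dimethoxybenzaldehyde | O=Cc1cc(OCOC)c(OC)c(OC)c1OCOC | intermediate
6 | creatinine (2-amino-1-methyl-1,5-dihydro-4H-imidazol-4-one) | CN1CC(=O)N=C1N | starting material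
7 | (E)-2-amino-5-[2,5-bis(methoxymethoxy)-3,4-dimethoxybenzylidene]-1-methyl-1,5-dihydro-4H-imidazol-4-one | CN1C(N)=NC(=O)/C1=C\c1cc(OCOC)c(OC)c(OC)c1OCOC | intermediate
8 | (E)-2-[bis(tert-butoxycarbonyl)amino]-5-[2,5-bis(methoxymethoxy)-3,4-dimethoxybenzylidene]-1-methyl-1,5-dihydro-4H-imidazol-4-one | CN1C(N(C(=O)OC(C)(C)C)C(=O)OC(C)(C)C)=NC(=O)/C1=C\c1cc(OCOC)c(OC)c(OC)c1OCOC | intermediate
9 | racemic 2-[bis(tert-butoxycarbonyl)amino]-5-[2,5-bis(methoxymethoxy)-3,4-dimethoxybenzyl]-1-methyl-1,5-dihydro-4H-imidazol-4-one | CN1C(N(C(=O)OC(C)(C)C)C(=O)OC(C)(C)C)=NC(=O)C1Cc1cc(OCOC)c(OC)c(OC)c1OCOC | intermediate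
10 | potassium 2-[bis(tert-butoxycarbonyl)amino]-5-[2,5-bis(methoxymethoxy)-3,4-dimethoxybenzyl]-1-methylimidazol-4-olate | [K+].Cn1c(N(C(=O)OC(C)(C)C)C(=O)OC(C)(C)C)nc([O-])c1Cc1cc(OCOC)c(OC)c(OC)c1OCOC | intermediate
11 | 2-[bis(tert-butoxycarbonyl)amino]-5-[2,5-bis(methoxymethoxy)-3,4-dimethoxybenzyl]-1-methylimidazol-4-yl trifluoromethanesulfonate | Cn1c(N(C(=O)OC(C)(C)C)C(=O)OC(C)(C)C)nc(OS(=O)(=O)C(F)(F)F)c1Cc1cc(OCOC)c(OC)c(OC)c1OCOC | intermediate
12 | 4-methoxybenzyl chloride | COc1ccc(CCl)cc1 | starting material
13 | 4-methoxybenzylzinc chloride | COc1ccc(C[Zn]Cl)cc1 | intermediate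
14 | 2-[bis(tert-butoxycarbonyl)amino]-5-[2,5-bis(methoxymethoxy)-3,4-dimethoxybenzyl]-4-(4-methoxybenzyl)-1-methylimidazole | Cn1c(N(C(=O)OC(C)(C)C)C(=O)OC(C)(C)C)nc(Cc2ccc(OC)cc2)c1Cc1cc(OCOC)c(OC)c(OC)c1OCOC | intermediate
15 | 2-amino-5-(2,5-dihydroxy-3,4-dimethoxybenzyl)-4-(4-methoxybenzyl)-1-methylimidazole | Cn1c(N)nc(Cc2ccc(OC)cc2)c1Cc1cc(O)c(OC)c(OC)c1O | intermediate
16 | 1-methylparabanic acid (1-methylimidazolidine-2,4,5-trione) | CN1C(=O)NC(=O)C1=O | starting material
17 | 1-methyl-4-(trimethylsilyloxy)-1H-imidazole-2,5-dione | CN1C(=O)N=C(O[Si](C)(C)C)C1=O | intermediate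
18 | 2-amino-5-[3,4-dimethoxy-2,5-bis(trimethylsilyloxy)benzyl]-4-(4-methoxybenzyl)-1-methylimidazole | Cn1c(N)nc(Cc2ccc(OC)cc2)c1Cc1cc(O[Si](C)(C)C)c(OC)c(OC)c1O[Si](C)(C)C | intermediate
19 | bis(trimethylsilyl) ether of naamidine E | COc1ccc(Cc2nc(NC3=NC(=O)N(C)C3=O)n(C)c2Cc2cc(O[Si](C)(C)C)c(OC)c(OC)c2O[Si](C)(C)C)cc1 | intermediate
20 | naamidine E | COc1ccc(Cc2nc(NC3=NC(=O)N(C)C3=O)n(C)c2Cc2cc(O)c(OC)c(OC)c2O)cc1 | target

**Count**

Total steps: 11. Longest linear sequence: 10 (steps 1–7, 9, 10, 11); step 8 is the one-step side branch.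

**Steps most likely to fail**

1. Step 7 (enol triflation). The sulfonyl group may be delivered to N3 instead of O4, the S–O bond of the product may be cleaved by adventitious nucleophiles, or the triflate may hydrolyse during isolation. The fallback sets out from 9 and changes the electrophile class. Deprotonation with NaH in THF at 0 °C and trapping with nonafluorobutane-1-sulfonyl fluoride should give 2-[bis(tert-butoxycarbonyl)amino]-5-[2,5-bis(methoxymethoxy)-3,4-dimethoxybenzyl]-1-methylimidazol-4-yl nonafluorobutane-1-sulfonate F1, a sulfonate that is expected to tolerate water and silica better. F1 is then coupled with 13 under Pd(OAc)2/SPhos as in step 9, and the route is rejoined at 14.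

2. Step 9 (Negishi coupling). Oxidative addition into the electron-rich, ortho-substituted heteroaryl triflate may be slow, which leaves time for attack of the organozinc at sulfur, for homocoupling of the benzyl groups and for protodemetalation. The fallback sets out from 13 and replaces the zinc nucleophile by a neutral tin nucleophile. Quenching 13 with Bu3SnCl in THF should give tributyl(4-methoxybenzyl)stannane F2. A Stille coupling of 11 with F2 (Pd(PPh3)4, LiCl, dioxane, 100 °C) forms the same C4–CH2 bond without a reagent that can attack the sulfonate, and the route is rejoined at 14.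

3. Step 11 (amidine-forming condensation). The hydroquinone may oxidise in air if the transient trimethylsilyl ethers are lost during the long heating or the work-up, and the amine may add twice or at the wrong carbonyl while the substrate decomposes. The fallback sets out from 15 and protects the phenols in an isolable form. TBSCl and imidazole in DMF should give 2-amino-5-[2,5-bis(tert-butyldimethylsilyloxy)-3,4-dimethoxybenzyl]-4-(4-methoxybenzyl)-1-methylimidazole F3, which can be purified in air. F3 is condensed with silyl imidate 17 (from 16 and BSA, MeCN then toluene, 100 °C) to the bis(tert-butyldimethylsilyl) ether of naamidine E F4. Desilylation with HF·pyridine in THF at 0 °C, which avoids the basic conditions that would open the dehydrohydantoin, returns to the route at 20.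

**Further compounds**

F1 | step 7 | 2-[bis(tert-butoxycarbonyl)amino]-5-[2,5-bis(methoxymethoxy)-3,4-dimethoxybenzyl]-1-methylimidazol-4-yl nonafluorobutane-1-sulfonate | Cn1c(N(C(=O)OC(C)(C)C)C(=O)OC(C)(C)C)nc(OS(=O)(=O)C(F)(F)C(F)(F)C(F)(F)C(F)(F)F)c1Cc1cc(OCOC)c(OC)c(OC)c1OCOC
F2 | step 9 | tributyl(4-methoxybenzyl)stannane | CCCC[Sn](CCCC)(CCCC)Cc1ccc(OC)cc1
F3 | step 11 | 2-amino-5-[2,5-bis(tert-butyldimethylsilyloxy)-3,4-dimethoxybenzyl]-4-(4-methoxybenzyl)-1-methylimidazole | Cn1c(N)nc(Cc2ccc(OC)cc2)c1Cc1cc(O[Si](C)(C)C(C)(C)C)c(OC)c(OC)c1O[Si](C)(C)C(C)(C)C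
F4 | step 11 | bis(tert-butyldimethylsilyl) ether of naamidine E | COc1ccc(Cc2nc(NC3=NC(=O)N(C)C3=O)n(C)c2Cc2cc(O[Si](C)(C)C(C)(C)C)c(OC)c(OC)c2O[Si](C)(C)C(C)(C)C)cc1
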